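The route rests on disconnecting the aryl ether bond O1–C8a of pyran ring C in the upper epicatechin unit, exploiting the fact that C8a of its 5,7-dioxygenated ring A can carry fluoride as a leaving group. Ring A therefore comes from 1,3,5-trifluorobenzene. The precursor is an open-chain 1,3-diarylpropane-1,3-diol 2-allyl ether whose syn C2/C3 array (flavan numbering) comes from a glycolate aldol. In one operation the C2 alkoxide displaces fluoride (SNAr), closing ring C with retention at C2 and giving the 2,3-cis flavan-4-ol electrophile. After bromine capping, two orthogonal Friedel–Crafts couplings (C4–O, then C4–S activation) attach epicatechin-derived middle and lower units; galloylation and hydrogenolysis finish.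

Key step: step 7

Remark: flavan numbering (O1, C2, C3, C4, C4a, C5–C8, C8a) is used for each unit; the upper unit is bonded through C4 to C6 of the middle unit, and the lower unit has the C4 methylene group.
Remark: the C4 carbinol carbon of 13–18 is carried as a mixture of epimers (no stereo mark in the SMILES) because it becomes a planar cation in step 14; 2-(allyloxy)acetic acid and 3,4,5-tris(benzyloxy)benzoyl chloride are taken as purchasable.

Step 1
Reactants: 1 1,3,5-trifluorobenzene
Product: 2 1,3-bis(benzyloxy)-5-fluorobenzene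
Conditions: BnOH (2.1 equiv), NaH (2.2 equiv), NMP, 0 °C → 80 °C
Reagents that add atoms: benzyl alcohol, OCc1ccccc1
Why: Twofold nucleophilic aromatic substitution (SNAr) of fluoride by benzyl oxide should stop at the bis-ether because each alkoxy group lowers the electrophilicity of the ring, which keeps one C–F bond as the later leaving group at C8a.

Step 2
Reactants: 3 (S)-4-benzyloxazolidin-2-one; 4 2-(allyloxy)acetic acid
Product: 6 (S)-3-[2-(allyloxy)acetyl]-4-benzyloxazolidin-2-one, via mixed pivalic anhydride 5 (not isolated)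
Conditions: PivCl, Et3N, THF, −20 °C; then LiCl, 3, −20 °C → rt
Reagents that add atoms: none
Why: N-Acylation of the oxazolidinone through the mixed anhydride (LiCl/Et3N protocol) should occur at the less hindered allyloxyacetyl carbonyl and installs a glycolate that already carries the future C3 oxygen as a base-stable, non-migrating allyl ether.

Step 3
Reactants: 6 (S)-3-[2-(allyloxy)acetyl]-4-benzyloxazolidin-2-one; 7 3,4-bis(benzyloxy)benzaldehyde
Product: 9 (S)-4-benzyl-3-[(2S,3R)-2-(allyloxy)-3-[3,4-bis(benzyloxy)phenyl]-3-hydroxypropanoyl]oxazolidin-2-one, via dibutylboron enolate 8 (not isolated)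
Conditions: Bu2BOTf, Et3N, CH2Cl2, −78 → 0 °C; then 7, −78 → 0 °C; pH 7 buffer/MeOH work-up
Reagents that add atoms: none
Why: Evans syn glycolate aldol: the Z boron enolate should react through a closed Zimmerman–Traxler transition state on the face away from the auxiliary benzyl group, which sets the (2S,3R) syn array that becomes C3 and C2 of the upper flavan unit.

Step 4
Reactants: 9 (S)-4-benzyl-3-[(2S,3R)-2-(allyloxy)-3-[3,4-bis(benzyloxy)phenyl]-3-hydroxypropanoyl]oxazolidin-2-one
Product: 10 (2S,3R)-2-(allyloxy)-3-[3,4-bis(benzyloxy)phenyl]-3-hydroxy-N-methoxy-N-methylpropanamide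
Conditions: MeNHOMe·HCl, AlMe3, CH2Cl2, −10 °C → rt
Reagents that add atoms: N,O-dimethylhydroxylamine hydrochloride, CNOC.Cl
Why: Aluminium amide transamination of the aldol imide, assisted by the free β-hydroxyl, should give the Weinreb amide without touching either new stereocentre and releases the auxiliary.

Step 5
Reactants: 10 (2S,3R)-2-(allyloxy)-3-[3,4-bis(benzyloxy)phenyl]-3-hydroxy-N-methoxy-N-methylpropanamide; 2 1,3-bis(benzyloxy)-5-fluorobenzene
Product: 12 (2S,3R)-2-(allyloxy)-1-[2,4-bis(benzyloxy)-6-fluorophenyl]-3-[3,4-bis(benzyloxy)phenyl]-3-hydroxypropan-1-one, via aryllithium 11 (not isolated)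
Conditions: 2 (3.2 equiv), n-BuLi (3.0 equiv), THF, −78 °C; then 10, −78 °C; aq NH4Cl at −78 °C
Reagents that add atoms: none
Why: Ortho-lithiation of 2 at the C–H between fluorine and a benzyloxy group, followed by acyl substitution on the Weinreb amide (chelated tetrahedral adduct, no over-addition; the first equivalent of aryllithium is consumed by the hydroxyl), should attach ring A with its fluorine ortho to the new C4 carbonyl.

Step 6
Reactants: 12 (2S,3R)-2-(allyloxy)-1-[2,4-bis(benzyloxy)-6-fluorophenyl]-3-[3,4-bis(benzyloxy)phenyl]-3-hydroxypropan-1-one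
Product: 13 (2S,3R)-2-(allyloxy)-1-[2,4-bis(benzyloxy)-6-fluorophenyl]-3-[3,4-bis(benzyloxy)phenyl]propane-1,3-diol (C1 epimers)
Conditions: NaBH4, THF/MeOH, 0 °C
Reagents that add atoms: none
Why: Borohydride reduction of the aryl ketone should give the C4 carbinol, whose configuration is irrelevant because it is lost at the cation stage, and removes the retro-aldol pathway before the basic ring closure.

Step 7
Reactants: 13 (2S,3R)-2-(allyloxy)-1-[2,4-bis(benzyloxy)-6-fluorophenyl]-3-[3,4-bis(benzyloxy)phenyl]propane-1,3-diol (C1 epimers)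
Product: 15 (2R,3R)-3-(allyloxy)-5,7-bis(benzyloxy)-2-[3,4-bis(benzyloxy)phenyl]chroman-4-ol (2,3-cis; C4 epimers), via dipotassium dialkoxide 14 (not isolated)
Conditions: KH (2.5 equiv), DMF, 0 °C → rt
Reagents that add atoms: none
Why: KH converts both hydroxyls of 13 into potassium alkoxides, and the C2 alkoxide should add to C8a (ipso to fluorine) to give a Meisenheimer anion whose charge at C8, C6 and C4a is stabilised inductively by the flanking C7 and C5 benzyloxy groups, before fluoride is lost; the closest known reaction type is the intramolecular SNAr etherification of a fluoroarene used for pyran closure in de novo flavan-3-ol synthesis. The one ring formed, pyran ring C, closes in a 6-exo-trig addition–elimination mode. No stereocentre is created: the C2–O bond is never broken, so the syn C2/C3 relationship from the aldol is carried with retention into the 2,3-cis (epi) flavan, without the benzylic cation that scrambles C2 in acid-mediated closures, and the C4 carbinol stays an epimer mixture that step 14 erases. The step needs chemoselection among three oxygens: the C3 oxygen, which would give a five-membered dihydrobenzofuran, is blocked as its allyl ether, and the C4 alkoxide could reach C8a only through a four-membered ring, so only the six-membered closure is open. Fluoride is the only leaving group on ring A at this stage, since the aryl bromides are introduced afterwards.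

Step 8
Reactants: 15 (2R,3R)-3-(allyloxy)-5,7-bis(benzyloxy)-2-[3,4-bis(benzyloxy)phenyl]chroman-4-ol (2,3-cis; C4 epimers)
Product: 16 (2R,3R)-3-(allyloxy)-5,7-bis(benzyloxy)-6,8-dibromo-2-[3,4-bis(benzyloxy)phenyl]chroman-4-ol (2,3-cis; C4 epimers)
Conditions: NBS (2.05 equiv), CH2Cl2, −78 → 0 °C
Reagents that add atoms: N-bromosuccinimide, O=C1CCC(=O)N1Br
Why: Electrophilic aromatic bromination should occupy the only two free positions of the phloroglucinol-type ring A (C8, then C6), which caps the upper unit against self-condensation in the Friedel–Crafts steps while the less activated catechol ring and the terminal alkene stay untouched at low temperature.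

Step 9
Reactants: 16 (2R,3R)-3-(allyloxy)-5,7-bis(benzyloxy)-6,8-dibromo-2-[3,4-bis(benzyloxy)phenyl]chroman-4-ol (2,3-cis; C4 epimers)
Product: 18 (2R,3R)-5,7-bis(benzyloxy)-6,8-dibromo-2-[3,4-bis(benzyloxy)phenyl]chromane-3,4-diol (2,3-cis; C4 epimers), via propenyl ether 17 (not isolated)
Conditions: [Ir(cod)(PMePh2)2]PF6 (3 mol %, pre-activated with H2), THF, rt; then 0.1 M aq HCl, rt
Reagents that add atoms: none
Why: Iridium-hydride-catalysed isomerisation of the allyl ether to the prop-1-enyl ether and mild acidic hydrolysis of this enol ether should free the C3 hydroxyl while benzyl ethers and aryl bromides stay intact, and any reversible ionisation at C4 only returns the carbinol because ring A is capped.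

Step 10
Reactants: 19 (−)-epicatechin
Product: 20 5,7,3',4'-tetra-O-benzyl-(−)-epicatechin
Conditions: BnBr (4.4 equiv), K2CO3, DMF, 0 °C → rt
Reagents that add atoms: benzyl bromide, BrCc1ccccc1
Why: Williamson etherification with the weak base K2CO3 should alkylate only the four phenolic hydroxyls and leave the less acidic C3 hydroxyl free.

Step 11
Reactants: 20 5,7,3',4'-tetra-O-benzyl-(−)-epicatechin
Product: 21 5,7,3',4'-tetra-O-benzyl-4β-(2-ethoxyethoxy)epicatechin (2R; 2,3-cis; 3,4-trans)
Conditions: DDQ (2 equiv), 2-ethoxyethanol (5 equiv), CH2Cl2, rt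
Reagents that add atoms: 2-ethoxyethanol, CCOCCO
Why: DDQ should abstract hydride from the benzylic C4 position activated by the trioxygenated ring A (benzylic oxidation through the C4 cation), and the alcohol adds trans to the C3 hydroxyl, which sets the 4β configuration.

Step 12
Reactants: 21 5,7,3',4'-tetra-O-benzyl-4β-(2-ethoxyethoxy)epicatechin
Product: 22 5,7,3',4'-tetra-O-benzyl-8-bromo-4β-(2-ethoxyethoxy)epicatechin
Conditions: NBS (1.0 equiv), CH2Cl2, −78 °C → rt
Reagents that add atoms: N-bromosuccinimide, O=C1CCC(=O)N1Br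
Why: Electrophilic bromination with one equivalent of NBS should go to C8, the more nucleophilic of the two free ring A positions of 5,7-di-O-benzyl flavans, which leaves C6 as the only site for the interflavan bond.

Step 13
Reactants: 22 5,7,3',4'-tetra-O-benzyl-8-bromo-4β-(2-ethoxyethoxy)epicatechin
Product: 23 5,7,3',4'-tetra-O-benzyl-4β-(benzylsulfanyl)-8-bromoepicatechin (2R; 2,3-cis; 3,4-trans)
Conditions: BnSH (3 equiv), BF3·OEt2 (0.3 equiv), CH2Cl2, −78 → −20 °C
Reagents that add atoms: benzyl mercaptan, SCc1ccccc1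
Why: Lewis-acid-promoted SN1 exchange at C4 should ionise the ether to the C4 cation, to which the thiol adds on the β face trans to the C3 hydroxyl (the outcome of procyanidin thiolysis), turning the hard oxygen leaving group into a soft sulfur leaving group that survives the next Lewis acid step.

Step 14
Reactants: 18 (2R,3R)-5,7-bis(benzyloxy)-6,8-dibromo-2-[3,4-bis(benzyloxy)phenyl]chromane-3,4-diol (2,3-cis; C4 epimers); 23 5,7,3',4'-tetra-O-benzyl-4β-(benzylsulfanyl)-8-bromoepicatechin
Product: 24 (4β→6)-linked dimer: upper unit 5,7,3',4'-tetra-O-benzyl-6,8-dibromoepicatechin bonded from C4 (β) to C6 of the middle unit 5,7,3',4'-tetra-O-benzyl-4β-(benzylsulfanyl)-8-bromoepicatechin; both C3 hydroxyls free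
Conditions: 23 (1.5 equiv), BF3·OEt2 (0.5 equiv), 4 Å MS, CH2Cl2, −78 → −40 °C
Reagents that add atoms: none
Why: Dehydrative Friedel–Crafts alkylation: BF3 should ionise either C4 epimer of 18 to the same flavan-4-yl cation, which cannot attack its own capped ring A and is taken by C6 of 23 (C8 blocked by bromine) on the β face trans to the C3 hydroxyl and the C2 aryl group, so the upper 4β centre is set stereoconvergently while the C–S bond of 23 is inert to the hard Lewis acid at low temperature.

Step 15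
Reactants: 24 (4β→6)-linked dimer with 4β-benzylsulfanyl group on the middle unit; 20 5,7,3',4'-tetra-O-benzyl-(−)-epicatechin
Product: 25 trimer triol: dodeca-O-benzyl-6,8-dibromoepicatechin-(4β→6)-8-bromoepicatechin-(4β→8)-epicatechin with three free C3 hydroxyls
Conditions: 20 (3 equiv), AgBF4 (2.5 equiv), THF/CH2Cl2, 0 °C, dark
Reagents that add atoms: none
Why: Thiophilic activation of the benzylic thioether by AgBF4 should give the middle-unit C4 cation, which is captured by the most nucleophilic position (C8) of excess 20 on the β face trans to the C3 hydroxyl, setting the second 4β centre, and the electrophile cannot oligomerise because all its ring A positions are substituted.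

Step 16
Reactants: 25 trimer triol; 26 3,4,5-tris(benzyloxy)benzoyl chloride (three molecules are consumed per molecule of 25)
Product: 27 fully protected trimer tris(3,4,5-tri-O-benzylgallate): 25 esterified at the C3 oxygen of all three units
Conditions: 3,4,5-tris(benzyloxy)benzoyl chloride (4.5 equiv), DMAP, pyridine, CH2Cl2, rt → 40 °C
Reagents that add atoms: 3,4,5-tris(benzyloxy)benzoyl chloride, O=C(Cl)c1cc(OCc2ccccc2)c(OCc2ccccc2)c(OCc2ccccc2)c1
Why: DMAP-catalysed acyl transfer from the excess acid chloride should esterify all three secondary C3 hydroxyls, the only free hydroxyls in the molecule, so that three 3,4,5-tris(benzyloxy)benzoyl groups are incorporated per molecule of 25 while the C3 configurations are untouched because only O–H bonds react.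

Step 17
Reactants: 27 fully protected trimer tris(3,4,5-tri-O-benzylgallate)
Product: 28 epicatechin-3-O-gallate-(4β→6)-epicatechin-3-O-gallate-(4β→8)-epicatechin-3-O-gallate (target)
Conditions: H2 (1 atm), Pd(OH)2/C, Et3N (3 equiv), THF/MeOH/H2O, rt
Reagents that add atoms: none
Why: Palladium-catalysed hydrogenolysis should cleave the twenty-one O-benzyl groups and, in the same operation, the three aryl C–Br caps, with triethylamine buffering the HBr so that the acid-labile interflavan bonds and the gallate esters survive.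

Compound list
1 | 1,3,5-trifluorobenzene | Fc1cc(F)cc(F)c1 | starting material
2 | 1,3-bis(benzyloxy)-5-fluorobenzene | Fc1cc(OCc2ccccc2)cc(OCc2ccccc2)c1 | intermediate
3 | (S)-4-benzyloxazolidin-2-one | O=C1N[C@@H](Cc2ccccc2)CO1 | starting material
4 | 2-(allyloxy)acetic acid | C=CCOCC(=O)O | starting material
5 | 2-(allyloxy)acetic pivalic anhydride | C=CCOCC(=O)OC(=O)C(C)(C)C | intermediate (not isolated)
6 | (S)-3-[2-(allyloxy)acetyl]-4-benzyloxazolidin-2-one | C=CCOCC(=O)N1[C@@H](Cc2ccccc2)COC1=O | intermediate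
7 | 3,4-bis(benzyloxy)benzaldehyde | O=Cc1ccc(OCc2ccccc2)c(OCc2ccccc2)c1 | starting material
8 | (Z)-dibutylboron enolate of 6 | C=CCO/C=C(\OB(CCCC)CCCC)N1[C@@H](Cc2ccccc2)COC1=O | intermediate (not isolated)
9 | (S)-4-benzyl-3-[(2S,3R)-2-(allyloxy)-3-[3,4-bis(benzyloxy)phenyl]-3-hydroxypropanoyl]oxazolidin-2-one | O=C(N1[C@@H](Cc2ccccc2)COC1=O)[C@@H](OCC=C)[C@H](O)c1ccc(OCc2ccccc2)c(OCc2ccccc2)c1 | intermediate
10 | (2S,3R)-2-(allyloxy)-3-[3,4-bis(benzyloxy)phenyl]-3-hydroxy-N-methoxy-N-methylpropanamide | CON(C)C(=O)[C@@H](OCC=C)[C@H](O)c1ccc(OCc2ccccc2)c(OCc2ccccc2)c1 | intermediate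
11 | [2,4-bis(benzyloxy)-6-fluorophenyl]lithium | [Li]c1c(F)cc(OCc2ccccc2)cc1OCc1ccccc1 | intermediate (not isolated)
12 | (2S,3R)-2-(allyloxy)-1-[2,4-bis(benzyloxy)-6-fluorophenyl]-3-[3,4-bis(benzyloxy)phenyl]-3-hydroxypropan-1-one | O=C(c1c(F)cc(OCc2ccccc2)cc1OCc1ccccc1)[C@@H](OCC=C)[C@H](O)c1ccc(OCc2ccccc2)c(OCc2ccccc2)c1 | intermediate
13 | (2S,3R)-2-(allyloxy)-1-[2,4-bis(benzyloxy)-6-fluorophenyl]-3-[3,4-bis(benzyloxy)phenyl]propane-1,3-diol, mixture of C1 epimers | OC(c1c(F)cc(OCc2ccccc2)cc1OCc1ccccc1)[C@@H](OCC=C)[C@H](O)c1ccc(OCc2ccccc2)c(OCc2ccccc2)c1 | intermediate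
14 | dipotassium 1,3-dialkoxide of 13 | [K+].[K+].[O-]C(c1c(F)cc(OCc2ccccc2)cc1OCc1ccccc1)[C@@H](OCC=C)[C@H]([O-])c1ccc(OCc2ccccc2)c(OCc2ccccc2)c1 | intermediate (not isolated)
15 | (2R,3R)-3-(allyloxy)-5,7-bis(benzyloxy)-2-[3,4-bis(benzyloxy)phenyl]chroman-4-ol, 2,3-cis, mixture of C4 epimers | C=CCO[C@@H]1C(O)c2c(OCc3ccccc3)cc(OCc3ccccc3)cc2O[C@@H]1c1ccc(OCc2ccccc2)c(OCc2ccccc2)c1 | intermediate
16 | (2R,3R)-3-(allyloxy)-5,7-bis(benzyloxy)-6,8-dibromo-2-[3,4-bis(benzyloxy)phenyl]chroman-4-ol, 2,3-cis, mixture of C4 epimers | C=CCO[C@@H]1C(O)c2c(OCc3ccccc3)c(Br)c(OCc3ccccc3)c(Br)c2O[C@@H]1c1ccc(OCc2ccccc2)c(OCc2ccccc2)c1 | intermediate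
17 | 3-O-[(E)-prop-1-enyl] analogue of 16 | C/C=C/O[C@@H]1C(O)c2c(OCc3ccccc3)c(Br)c(OCc3ccccc3)c(Br)c2O[C@@H]1c1ccc(OCc2ccccc2)c(OCc2ccccc2)c1 | intermediate (not isolated)
18 | (2R,3R)-5,7-bis(benzyloxy)-6,8-dibromo-2-[3,4-bis(benzyloxy)phenyl]chromane-3,4-diol, 2,3-cis, mixture of C4 epimers | O[C@@H]1C(O)c2c(OCc3ccccc3)c(Br)c(OCc3ccccc3)c(Br)c2O[C@@H]1c1ccc(OCc2ccccc2)c(OCc2ccccc2)c1 | intermediate
19 | (−)-epicatechin, (2R,3R)-2-(3,4-dihydroxyphenyl)chromane-3,5,7-triol | O[C@@H]1Cc2c(O)cc(O)cc2O[C@@H]1c1ccc(O)c(O)c1 | starting material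
20 | 5,7,3',4'-tetra-O-benzyl-(−)-epicatechin | O[C@@H]1Cc2c(OCc3ccccc3)cc(OCc3ccccc3)cc2O[C@@H]1c1ccc(OCc2ccccc2)c(OCc2ccccc2)c1 | intermediate
21 | 5,7,3',4'-tetra-O-benzyl-4β-(2-ethoxyethoxy)epicatechin (2R, 2,3-cis, 3,4-trans) | O[C@@H]1[C@@H](OCCOCC)c2c(OCc3ccccc3)cc(OCc3ccccc3)cc2O[C@@H]1c1ccc(OCc2ccccc2)c(OCc2ccccc2)c1 | intermediate
22 | 5,7,3',4'-tetra-O-benzyl-8-bromo-4β-(2-ethoxyethoxy)epicatechin | O[C@@H]1[C@@H](OCCOCC)c2c(OCc3ccccc3)cc(OCc3ccccc3)c(Br)c2O[C@@H]1c1ccc(OCc2ccccc2)c(OCc2ccccc2)c1 | intermediate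
23 | 5,7,3',4'-tetra-O-benzyl-4β-(benzylsulfanyl)-8-bromoepicatechin | O[C@@H]1[C@@H](SCc2ccccc2)c2c(OCc3ccccc3)cc(OCc3ccccc3)c(Br)c2O[C@@H]1c1ccc(OCc2ccccc2)c(OCc2ccccc2)c1 | intermediate
24 | (4β→6) dimer: tetra-O-benzyl-6,8-dibromoepicatechin (upper) linked to tetra-O-benzyl-4β-(benzylsulfanyl)-8-bromoepicatechin (middle), both C3 hydroxyls free | O[C@@H]1[C@@H](c2c(OCc3ccccc3)c(Br)c3c(c2OCc2ccccc2)[C@H](SCc2ccccc2)[C@@H](O)[C@@H](c2ccc(OCc4ccccc4)c(OCc4ccccc4)c2)O3)c2c(OCc3ccccc3)c(Br)c(OCc3ccccc3)c(Br)c2O[C@@H]1c1ccc(OCc2ccccc2)c(OCc2ccccc2)c1 | intermediate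
25 | trimer triol: dodeca-O-benzyl-6,8-dibromoepicatechin-(4β→6)-8-bromoepicatechin-(4β→8)-epicatechin | O[C@@H]1[C@@H](c2c(OCc3ccccc3)c(Br)c3c(c2OCc2ccccc2)[C@H](c2c(OCc5ccccc5)cc(OCc5ccccc5)c4c2O[C@H](c2ccc(OCc5ccccc5)c(OCc5ccccc5)c2)[C@H](O)C4)[C@@H](O)[C@@H](c2ccc(OCc4ccccc4)c(OCc4ccccc4)c2)O3)c2c(OCc3ccccc3)c(Br)c(OCc3ccccc3)c(Br)c2O[C@@H]1c1ccc(OCc2ccccc2)c(OCc2ccccc2)c1 | intermediate
26 | 3,4,5-tris(benzyloxy)benzoyl chloride | O=C(Cl)c1cc(OCc2ccccc2)c(OCc2ccccc2)c(OCc2ccccc2)c1 | starting material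
27 | tris(3,4,5-tri-O-benzylgalloyl) ester of 25 (all three C3 oxygens acylated) | O=C(O[C@@H]1[C@@H](c2c(OCc3ccccc3)c(Br)c3c(c2OCc2ccccc2)[C@H](c2c(OCc5ccccc5)cc(OCc5ccccc5)c4c2O[C@H](c2ccc(OCc5ccccc5)c(OCc5ccccc5)c2)[C@H](OC(=O)c2cc(OCc5ccccc5)c(OCc5ccccc5)c(OCc5ccccc5)c2)C4)[C@@H](OC(=O)c2cc(OCc4ccccc4)c(OCc4ccccc4)c(OCc4ccccc4)c2)[C@@H](c2ccc(OCc4ccccc4)c(OCc4ccccc4)c2)O3)c2c(OCc3ccccc3)c(Br)c(OCc3ccccc3)c(Br)c2O[C@@H]1c1ccc(OCc2ccccc2)c(OCc2ccccc2)c1)c1cc(OCc2ccccc2)c(OCc2ccccc2)c(OCc2ccccc2)c1 | intermediate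
28 | epicatechin-3-O-gallate-(4β→6)-epicatechin-3-O-gallate-(4β→8)-epicatechin-3-O-gallate | O=C(O[C@@H]1[C@@H](c2c(O)cc3c(c2O)[C@H](c2c(O)cc(O)c4c2O[C@H](c2ccc(O)c(O)c2)[C@H](OC(=O)c2cc(O)c(O)c(O)c2)C4)[C@@H](OC(=O)c2cc(O)c(O)c(O)c2)[C@@H](c2ccc(O)c(O)c2)O3)c2c(O)cc(O)cc2O[C@@H]1c1ccc(O)c(O)c1)c1cc(O)c(O)c(O)c1 | target

Total step count: 17.
Longest linear sequence: 12 steps (steps 2–9, then 14–17).

Steps most likely to fail

Step 7. Addition of the alkoxide to the electron-rich, unactivated fluoroarene may be too slow, and long exposure to KH may degrade the dialkoxide (allyl-to-propenyl isomerisation, benzyl ether cleavage). The fallback sets out from 12 and comes back to the route at 15. The ring is closed one step earlier, on ketone 12, where the fluorine is ortho to the C4 carbonyl and therefore activated. K2CO3 in DMF at 0 °C should form the same O1–C8a bond by carbonyl-activated SNAr and give the 2,3-cis flavan-4-one F1. F1 is reduced at once with NaBH4 (THF/MeOH, −20 °C) to 15; the mild base and short contact time are chosen to limit epimerisation at C3 of the cis-flavanone.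

Step 14. Ionisation of the doubly brominated, less stabilised C4 carbinol may be slow, the water formed may deactivate the Lewis acid, and the higher temperature then needed may begin to activate the C–S bond of 23. The fallback sets out from 18 and comes back to the route at 24. Both hydroxyls of 18 are acetylated (Ac2O, DMAP, pyridine) to the 3,4-di-O-acetate F2. With BF3·OEt2 at −78 °C the C4 acetate should leave with anchimeric assistance of the C3 acetoxy group, and the bridged acetoxonium ion is opened by C6 of 23 on the β face to give the upper-unit 3-O-acetyl dimer F3. K2CO3 in MeOH/THF then removes the acetate to give 24.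

Step 15. Capture of the silver-generated cation by 20 may be slow, so that the cation is lost to side reactions or attacks C6 of 20, and silver thiolate may occlude material. The fallback sets out from 24 and comes back to the route at 25. Ionisation and C–C bond formation are separated: AgBF4 in MeOH/CH2Cl2 solvolyses 24 to the 4β-methoxy dimer F4. F4 is then condensed with 20 (4 equiv) under catalytic TMSOTf in CH2Cl2 at −78 °C, an oxygen-activated 4β→8 Friedel–Crafts coupling, to give 25.

Further compounds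
F1 | step 7 | (2R,3S)-3-(allyloxy)-5,7-bis(benzyloxy)-2-[3,4-bis(benzyloxy)phenyl]chroman-4-one (2,3-cis) | C=CCO[C@@H]1C(=O)c2c(OCc3ccccc3)cc(OCc3ccccc3)cc2O[C@@H]1c1ccc(OCc2ccccc2)c(OCc2ccccc2)c1
F2 | step 14 | 3,4-di-O-acetate of 18 (2R, 2,3-cis, C4 epimers) | CC(=O)O[C@@H]1C(OC(C)=O)c2c(OCc3ccccc3)c(Br)c(OCc3ccccc3)c(Br)c2O[C@@H]1c1ccc(OCc2ccccc2)c(OCc2ccccc2)c1
F3 | step 14 | upper-unit 3-O-acetate of dimer 24 | CC(=O)O[C@@H]1[C@@H](c2c(OCc3ccccc3)c(Br)c3c(c2OCc2ccccc2)[C@H](SCc2ccccc2)[C@@H](O)[C@@H](c2ccc(OCc4ccccc4)c(OCc4ccccc4)c2)O3)c2c(OCc3ccccc3)c(Br)c(OCc3ccccc3)c(Br)c2O[C@@H]1c1ccc(OCc2ccccc2)c(OCc2ccccc2)c1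
F4 | step 15 | 4β-methoxy analogue of dimer 24 (OMe in place of SBn at C4 of the middle unit) | O[C@@H]1[C@@H](c2c(OCc3ccccc3)c(Br)c3c(c2OCc2ccccc2)[C@H](OC)[C@@H](O)[C@@H](c2ccc(OCc4ccccc4)c(OCc4ccccc4)c2)O3)c2c(OCc3ccccc3)c(Br)c(OCc3ccccc3)c(Br)c2O[C@@H]1c1ccc(OCc2ccccc2)c(OCc2ccccc2)c1
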